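**Strategy**

The polyene is cut at C11=C12 and C11′=C12′ (Wittig reactions on the commercial C10 dialdehyde) and at C8–C9 (vinyllithium plus Weinreb amide); the ε-ring arrives intact in (R)-α-ionone. Everything rests on the 3-hydroxy-β-ring: its tetrasubstituted C5=C6 bond, flanked by quaternary C1 and the C7 methylene next to the C8 carbonyl, is the retron of radical addition to the central carbon of an allenoate. An acyclic silyloxy allenoate bearing an isopropenyl group, built from (S)-epichlorohydrin, is cyclised by iron-hydride hydrogen-atom transfer: the tertiary C1 radical attacks C6, creating the C1–C6 bond, the gem-dimethyl centre, the ring alkene and the C7 methylene at once. The 19-decenoate is added last.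

Key step: step 4

Remark: (R)-(+)-α-ionone (28) and 4-methoxybenzyl propargyl ether (16) are taken as purchasable; intermediates 7–13 are carried as mixtures at the methyl-bearing carbon or the allene axis, because both elements vanish in step 4.

**Route**

Step 1
Reactants: 1 (S)-epichlorohydrin; 2 isopropenylmagnesium bromide
Product: 4 (2S)-2-(2-methylprop-2-en-1-yl)oxirane, via chlorohydrin 3 (not isolated)
Conditions: 2 (1.2 equiv), CuI (10 mol %), THF, −40 → 0 °C; then powdered NaOH, Et2O, rt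
Reagents that add atoms: none
Why: Copper-catalysed Grignard opening of the epoxide at its CH2 terminus, then base-induced closure of the chlorohydrin (intramolecular Williamson reaction), relays the epoxide along the chain without touching the C–O stereocentre, so the configuration of 1 becomes that of the future C3.

Step 2
Reactants: 4 (2S)-2-(2-methylprop-2-en-1-yl)oxirane; 5 propionic acid
Product: 9 (4R)-4-[(tert-butyldimethylsilyl)oxy]-2,6-dimethylhept-6-enoic acid (2RS), via propionate dianion 6 (not isolated), via dilithium hydroxy acid salt 7 (not isolated), via bis-silyl compound 8 (not isolated)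
Conditions: LDA (2.0 equiv), THF/DMPU, 0 °C; then 4, 0 → 45 °C; then TBSCl (2.5 equiv), rt; then aq. citric acid (pH 4), THF, rt
Reagents that add atoms: tert-butyldimethylsilyl chloride, CC(C)(C)[Si](C)(C)Cl
Why: SN2 opening of the terminal epoxide carbon by the carboxylic acid dianion (enediolate alkylation) leaves the carbinol centre untouched, silylation in the same flask blocks lactonisation and the labile silyl ester is hydrolysed on work-up; the new α-methyl centre forms without control and is erased in step 3.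

Step 3
Reactants: 9 (4R)-4-[(tert-butyldimethylsilyl)oxy]-2,6-dimethylhept-6-enoic acid; 10 ethyl (triphenylphosphoranylidene)acetate
Product: 13 ethyl (6S)-6-[(tert-butyldimethylsilyl)oxy]-4,8-dimethylnona-2,3,8-trienoate, via acid chloride 11 (not isolated), via ketene 12 (not isolated)
Conditions: 1-chloro-N,N,2-trimethylprop-1-en-1-amine (1.1 equiv), CH2Cl2, 0 °C → rt; then added to 10 (1.05 equiv) and Et3N (1.2 equiv), CH2Cl2, 0 °C → rt
Reagents that add atoms: none
Why: Dehydrochlorination of the α-branched acid chloride gives a ketene whose C=O undergoes Wittig olefination with the stabilised ylide (ketene–Wittig allenoate synthesis) under neutral conditions that spare the silyl ether; the allene axis forms as a mixture and is destroyed in step 4.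

Step 4
Reactants: 13 ethyl (6S)-6-[(tert-butyldimethylsilyl)oxy]-4,8-dimethylnona-2,3,8-trienoate
Product: 14 ethyl 2-[(4R)-4-[(tert-butyldimethylsilyl)oxy]-2,6,6-trimethylcyclohex-1-en-1-yl]acetate
Conditions: Fe(acac)3 (30 mol %), PhSiH3 (2.5 equiv), EtOH (0.02 M), 60 °C, Ar
Reagents that add atoms: none
Why: Proposed new method: an iron hydride formed from Fe(acac)3 and PhSiH3 should transfer H• to the CH2 terminus of the electron-rich isopropenyl group (Markovnikov MHAT) to give the tertiary C1 radical, which adds to C6, the central and β-carbon of the allenoate; the α-ester radical at C7 is then reduced by Fe(II) to the enolate and protonated by ethanol at C7. The closest known reaction types are the iron-catalysed MHAT reductive olefin coupling (radical Giese cyclisation onto acrylates and enones) and radical addition to the central carbon of allenes. The one ring formed is the six-membered carbocycle C1–C6, closed in a 6-exo-dig mode on the ester-conjugated C6=C7 π-bond, while the orthogonal C5=C6 π-bond stays in the ring as the tetrasubstituted alkene. No stereocentre is created: C1 becomes the achiral gem-dimethyl carbon and the C3 centre, set by (S)-epichlorohydrin, is a spectator. The step needs HAT to the isopropenyl group rather than to the electron-poor allene, attack at C6 rather than C5 and protonation at C7 rather than C5; these should follow from the preference of the iron hydride for the electron-rich alkene, from polarity matching of the nucleophilic tertiary radical with the acrylate-like β-carbon (attack at C5 would give a vinyl radical and two adjacent quaternary carbons) and from kinetic α-protonation of the dienolate. It joins two carbons that are both electrophilic in polar terms (the Markovnikov carbon of an alkene and a Michael β-carbon).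

Step 5
Reactants: 14 ethyl 2-[(4R)-4-[(tert-butyldimethylsilyl)oxy]-2,6,6-trimethylcyclohex-1-en-1-yl]acetate
Product: 15 N-methoxy-N-methyl-2-[(4R)-4-[(tert-butyldimethylsilyl)oxy]-2,6,6-trimethylcyclohex-1-en-1-yl]acetamide
Conditions: MeNH(OMe)·HCl (1.5 equiv), i-PrMgCl (3.0 equiv), THF, −20 → 0 °C
Reagents that add atoms: N,O-dimethylhydroxylamine hydrochloride, CNOC.Cl
Why: Aminolysis of the ester by the chloromagnesium amide (Weinreb amide formation) is fast at low temperature and should not move the deconjugated ring double bond.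

Step 6
Reactants: 16 4-methoxybenzyl propargyl ether
Product: 18 methyl 4-[(4-methoxybenzyl)oxy]but-2-ynoate, via lithium acetylide 17 (not isolated)
Conditions: n-BuLi (1.05 equiv), THF, −78 °C; then ClCO2Me, −78 → 0 °C
Reagents that add atoms: methyl chloroformate, COC(=O)Cl
Why: Deprotonation of the terminal alkyne and C-acylation of the acetylide with the chloroformate installs the carbon that becomes C19.

Step 7
Reactants: 18 methyl 4-[(4-methoxybenzyl)oxy]but-2-ynoate
Product: 19 methyl (2E)-4-[(4-methoxybenzyl)oxy]-2-(tributylstannyl)but-2-enoate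
Conditions: Bu3SnH (1.1 equiv), Pd(PPh3)4 (2 mol %), THF, 0 °C → rt
Reagents that add atoms: tributyltin hydride, CCCC[SnH](CCCC)CCCC
Why: Palladium-catalysed syn-hydrostannation of an ynoate places tin α to the ester and hydrogen β on the same side, which fixes the two CH2O groups cis and so sets the later C9=C10 geometry.

Step 8
Reactants: 19 methyl (2E)-4-[(4-methoxybenzyl)oxy]-2-(tributylstannyl)but-2-enoate
Product: 20 (2E)-4-[(4-methoxybenzyl)oxy]-2-(tributylstannyl)but-2-en-1-ol
Conditions: DIBAL-H (2.2 equiv), CH2Cl2, −78 °C; Rochelle salt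
Reagents that add atoms: none
Why: Hydride reduction of the ester to the allylic alcohol (DIBAL reduction) leaves the vinylstannane and its geometry intact.

Step 9
Reactants: 20 (2E)-4-[(4-methoxybenzyl)oxy]-2-(tributylstannyl)but-2-en-1-ol
Product: 21 tert-butyl{[(2E)-4-[(4-methoxybenzyl)oxy]-2-(tributylstannyl)but-2-en-1-yl]oxy}dimethylsilane
Conditions: TBSCl (1.2 equiv), imidazole, DMF, rt
Reagents that add atoms: tert-butyldimethylsilyl chloride, CC(C)(C)[Si](C)(C)Cl
Why: Standard silylation of the primary alcohol gives the future C19 oxygen a protecting group orthogonal to the PMB ether on the future C11 oxygen.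

Step 10
Reactants: 21 tert-butyl{[(2E)-4-[(4-methoxybenzyl)oxy]-2-(tributylstannyl)but-2-en-1-yl]oxy}dimethylsilane; 15 N-methoxy-N-methyl-2-[(4R)-4-[(tert-butyldimethylsilyl)oxy]-2,6,6-trimethylcyclohex-1-en-1-yl]acetamide
Product: 23 (3E)-3-{[(tert-butyldimethylsilyl)oxy]methyl}-5-[(4-methoxybenzyl)oxy]-1-[(4R)-4-[(tert-butyldimethylsilyl)oxy]-2,6,6-trimethylcyclohex-1-en-1-yl]pent-3-en-2-one, via vinyllithium 22 (not isolated)
Conditions: 21, n-BuLi (1.05 equiv), THF, −78 °C; then 15, −78 → −20 °C; aq. NH4Cl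
Reagents that add atoms: none
Why: Tin–lithium exchange proceeds with retention of alkene geometry and the vinyllithium acylates the Weinreb amide through a chelated tetrahedral intermediate that prevents over-addition (Weinreb ketone synthesis), giving the C8 ketone with C8 trans to C11.

Step 11
Reactants: 23 (3E)-3-{[(tert-butyldimethylsilyl)oxy]methyl}-5-[(4-methoxybenzyl)oxy]-1-[(4R)-4-[(tert-butyldimethylsilyl)oxy]-2,6,6-trimethylcyclohex-1-en-1-yl]pent-3-en-2-one
Product: 24 (3E)-3-{[(tert-butyldimethylsilyl)oxy]methyl}-5-hydroxy-1-[(4R)-4-[(tert-butyldimethylsilyl)oxy]-2,6,6-trimethylcyclohex-1-en-1-yl]pent-3-en-2-one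
Conditions: DDQ (1.3 equiv), CH2Cl2/pH 7 buffer, 0 °C
Reagents that add atoms: none
Why: Oxidative cleavage of the PMB ether by DDQ (hydride abstraction, then hydrolysis of the oxocarbenium ion) frees only the C11 hydroxyl and leaves both silyl ethers in place.

Step 12
Reactants: 24 (3E)-3-{[(tert-butyldimethylsilyl)oxy]methyl}-5-hydroxy-1-[(4R)-4-[(tert-butyldimethylsilyl)oxy]-2,6,6-trimethylcyclohex-1-en-1-yl]pent-3-en-2-one
Product: 26 [(2E)-3-{[(tert-butyldimethylsilyl)oxy]methyl}-4-oxo-5-[(4R)-4-[(tert-butyldimethylsilyl)oxy]-2,6,6-trimethylcyclohex-1-en-1-yl]pent-2-en-1-yl]triphenylphosphonium bromide, via allylic bromide 25 (not isolated)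
Conditions: CBr4 (1.1 equiv), PPh3 (2.3 equiv), MeCN, 0 °C → rt
Reagents that add atoms: triphenylphosphine, c1ccc(cc1)P(c1ccccc1)c1ccccc1; carbon tetrabromide, BrC(Br)(Br)Br
Why: Appel bromination of the primary allylic alcohol is followed by SN2 quaternisation of the reactive γ-bromo enone by the second equivalent of phosphine.

Step 13
Reactants: 26 [(2E)-3-{[(tert-butyldimethylsilyl)oxy]methyl}-4-oxo-5-[(4R)-4-[(tert-butyldimethylsilyl)oxy]-2,6,6-trimethylcyclohex-1-en-1-yl]pent-2-en-1-yl]triphenylphosphonium bromide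
Product: 27 [(2E)-3-(hydroxymethyl)-5-[(4R)-4-hydroxy-2,6,6-trimethylcyclohex-1-en-1-yl]-4-oxopent-2-en-1-yl]triphenylphosphonium bromide
Conditions: aq. HF (48 %), MeCN, 0 °C → rt
Reagents that add atoms: none
Why: Acidic fluoride cleaves both silyl ethers at the stage of the robust phosphonium salt, so that no deprotection is needed on the sensitive carotenoid.

Step 14
Reactants: 28 (R)-α-ionone
Product: 29 (1E)-3-methyl-1-[(1R)-2,6,6-trimethylcyclohex-2-en-1-yl]penta-1,4-dien-3-ol (3RS)
Conditions: vinylMgBr (1.3 equiv), THF, −20 → 0 °C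
Reagents that add atoms: vinylmagnesium bromide, C=C[Mg]Br
Why: 1,2-Addition of the vinyl Grignard reagent to the methyl ketone gives the tertiary carbinol, whose new centre is uncontrolled and is erased in step 17.

Step 15
Reactants: 29 (1E)-3-methyl-1-[(1R)-2,6,6-trimethylcyclohex-2-en-1-yl]penta-1,4-dien-3-ol
Product: 30 (4R)-4-[(1E)-3-hydroxy-3-methylpenta-1,4-dien-1-yl]-3,5,5-trimethylcyclohex-2-en-1-one
Conditions: Rh2(cap)4 (1 mol %), t-BuOOH (70 % aq., 8 equiv), K2CO3 (0.5 equiv), CH2Cl2, rt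
Reagents that add atoms: tert-butyl hydroperoxide, CC(C)(C)OO
Why: Dirhodium caprolactamate-catalysed allylic C–H oxidation with t-BuOOH should take the ring CH2 next to the less substituted alkene carbon (C3) to the enone under basic conditions that spare the acid-labile tertiary carbinol.

Step 16
Reactants: 30 (4R)-4-[(1E)-3-hydroxy-3-methylpenta-1,4-dien-1-yl]-3,5,5-trimethylcyclohex-2-en-1-one
Product: 31 (1R,4R)-4-[(1E)-3-hydroxy-3-methylpenta-1,4-dien-1-yl]-3,5,5-trimethylcyclohex-2-en-1-ol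
Conditions: L-Selectride (2.5 equiv), THF, −78 °C
Reagents that add atoms: none
Why: 1,2-Reduction of the β,β-disubstituted enone by the bulky hydride should occur anti to the axial C1 methyl in the half-chair that holds the C6 side chain pseudo-axial (A1,2 strain with the C5 methyl), which gives the 3,6-trans alcohol with the new centre R.

Step 17
Reactants: 31 (1R,4R)-4-[(1E)-3-hydroxy-3-methylpenta-1,4-dien-1-yl]-3,5,5-trimethylcyclohex-2-en-1-ol
Product: 32 [(2E,4E)-5-[(1R,4R)-4-hydroxy-2,6,6-trimethylcyclohex-2-en-1-yl]-3-methylpenta-2,4-dien-1-yl]triphenylphosphonium bromide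
Conditions: PPh3·HBr (1.05 equiv), CH2Cl2, 0 °C → rt
Reagents that add atoms: triphenylphosphine hydrobromide, [Br-].[PH+](c1ccccc1)(c1ccccc1)c1ccccc1
Why: Ionisation of the tertiary doubly allylic alcohol and capture of the pentadienyl cation at its primary terminus by phosphine (the usual C15 Wittig salt formation) should give the conjugated E,E salt, while the less easily ionised secondary ring alcohol is spared by the stoichiometric acid in a non-nucleophilic solvent.

Step 18
Reactants: 32 [(2E,4E)-5-[(1R,4R)-4-hydroxy-2,6,6-trimethylcyclohex-2-en-1-yl]-3-methylpenta-2,4-dien-1-yl]triphenylphosphonium bromide; 33 (2E,4E,6E)-2,7-dimethylocta-2,4,6-trienedial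
Product: 35 (2E,4E,6E,8E,10E,12E)-13-[(1R,4R)-4-hydroxy-2,6,6-trimethylcyclohex-2-en-1-yl]-2,7,11-trimethyltrideca-2,4,6,8,10,12-hexaenal, via C15 ylide 34 (not isolated)
Conditions: 33 (3 equiv), NaOMe (1.1 equiv), CH2Cl2/MeOH, −10 °C → rt, dark; then heptane, 80 °C
Reagents that add atoms: none
Why: Wittig olefination of one aldehyde of the symmetrical dialdehyde, used in excess to suppress double condensation, forms C11′=C12′, and thermal equilibration is expected to converge any Z isomer on the all-E aldehyde.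

Step 19
Reactants: 27 [(2E)-3-(hydroxymethyl)-5-[(4R)-4-hydroxy-2,6,6-trimethylcyclohex-1-en-1-yl]-4-oxopent-2-en-1-yl]triphenylphosphonium bromide; 35 (2E,4E,6E,8E,10E,12E)-13-[(1R,4R)-4-hydroxy-2,6,6-trimethylcyclohex-2-en-1-yl]-2,7,11-trimethyltrideca-2,4,6,8,10,12-hexaenal
Product: 37 (3R,3′R,6′R)-3,3′,19-trihydroxy-7,8-dihydro-β,ε-caroten-8-one, via keto ylide 36 (not isolated)
Conditions: NaOMe (1.1 equiv), CH2Cl2/MeOH, 0 °C → rt, Ar, dark
Reagents that add atoms: none
Why: Wittig olefination of the vinylogous keto-stabilised ylide, which forms selectively at C11 because that position is far more acidic than C7 or the hydroxyl groups, should give the E-configured C11=C12 bond and complete the C40 chain.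

Step 20
Reactants: 37 (3R,3′R,6′R)-3,3′,19-trihydroxy-7,8-dihydro-β,ε-caroten-8-one; 38 (2E)-dec-2-enoic acid
Product: 40 (3R,3′R,6′R)-3,3′-dihydroxy-8-oxo-7,8-dihydro-β,ε-caroten-19-yl (2E)-dec-2-enoate, via O-acylisourea 39 (not isolated)
Conditions: 38 (1.05 equiv), DIC (1.1 equiv), DMAP (5 mol %), CH2Cl2, −20 → 0 °C, dark
Reagents that add atoms: none
Why: Carbodiimide/DMAP esterification (Steglich) with one equivalent of acid at low temperature should acylate the primary allylic C19 hydroxyl faster than the two secondary ring hydroxyls.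

**Compound list**

1 | (S)-epichlorohydrin | ClC[C@@H]1CO1 | starting material
2 | isopropenylmagnesium bromide | CC(=C)[Mg]Br | starting material
3 | (2S)-1-chloro-4-methylpent-4-en-2-ol (as its magnesium alkoxide) | ClC[C@@H](O)CC(C)=C | intermediate (not isolated)
4 | (2S)-2-(2-methylprop-2-en-1-yl)oxirane | C=C(C)C[C@H]1CO1 | intermediate
5 | propionic acid | CCC(=O)O | starting material
6 | dilithium enediolate of propionic acid | CC=C(O[Li])O[Li] | intermediate (not isolated)
7 | dilithium (4R)-2,6-dimethyl-4-oxidohept-6-enoate (2RS) | [Li]OC(=O)C(C)C[C@@H](O[Li])CC(C)=C | intermediate (not isolated)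
8 | tert-butyldimethylsilyl (4R)-4-[(tert-butyldimethylsilyl)oxy]-2,6-dimethylhept-6-enoate (2RS) | CC(C)(C)[Si](C)(C)OC(=O)C(C)C[C@@H](O[Si](C)(C)C(C)(C)C)CC(C)=C | intermediate (not isolated)
9 | (4R)-4-[(tert-butyldimethylsilyl)oxy]-2,6-dimethylhept-6-enoic acid (2RS) | OC(=O)C(C)C[C@@H](O[Si](C)(C)C(C)(C)C)CC(C)=C | intermediate
10 | ethyl (triphenylphosphoranylidene)acetate | CCOC(=O)C=P(c1ccccc1)(c1ccccc1)c1ccccc1 | starting material
11 | (4R)-4-[(tert-butyldimethylsilyl)oxy]-2,6-dimethylhept-6-enoyl chloride (2RS) | ClC(=O)C(C)C[C@@H](O[Si](C)(C)C(C)(C)C)CC(C)=C | intermediate (not isolated)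
12 | (4S)-4-[(tert-butyldimethylsilyl)oxy]-2,6-dimethylhepta-1,6-dien-1-one (ketene) | O=C=C(C)C[C@@H](O[Si](C)(C)C(C)(C)C)CC(C)=C | intermediate (not isolated)
13 | ethyl (6S)-6-[(tert-butyldimethylsilyl)oxy]-4,8-dimethylnona-2,3,8-trienoate (both allene-axis isomers) | CCOC(=O)C=C=C(C)C[C@@H](O[Si](C)(C)C(C)(C)C)CC(C)=C | intermediate
14 | ethyl 2-[(4R)-4-[(tert-butyldimethylsilyl)oxy]-2,6,6-trimethylcyclohex-1-en-1-yl]acetate | CCOC(=O)CC1=C(C)C[C@@H](O[Si](C)(C)C(C)(C)C)CC1(C)C | intermediate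
15 | N-methoxy-N-methyl-2-[(4R)-4-[(tert-butyldimethylsilyl)oxy]-2,6,6-trimethylcyclohex-1-en-1-yl]acetamide | CON(C)C(=O)CC1=C(C)C[C@@H](O[Si](C)(C)C(C)(C)C)CC1(C)C | intermediate
16 | 4-methoxybenzyl propargyl ether | C#CCOCc1ccc(OC)cc1 | starting material
17 | lithium acetylide of 16 | [Li]C#CCOCc1ccc(OC)cc1 | intermediate (not isolated)
18 | methyl 4-[(4-methoxybenzyl)oxy]but-2-ynoate | COC(=O)C#CCOCc1ccc(OC)cc1 | intermediate
19 | methyl (2E)-4-[(4-methoxybenzyl)oxy]-2-(tributylstannyl)but-2-enoate | CCCC[Sn](CCCC)(CCCC)/C(C(=O)OC)=C/COCc1ccc(OC)cc1 | intermediate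
20 | (2E)-4-[(4-methoxybenzyl)oxy]-2-(tributylstannyl)but-2-en-1-ol | CCCC[Sn](CCCC)(CCCC)/C(CO)=C/COCc1ccc(OC)cc1 | intermediate
21 | tert-butyl{[(2E)-4-[(4-methoxybenzyl)oxy]-2-(tributylstannyl)but-2-en-1-yl]oxy}dimethylsilane | CCCC[Sn](CCCC)(CCCC)/C(CO[Si](C)(C)C(C)(C)C)=C/COCc1ccc(OC)cc1 | intermediate
22 | vinyllithium from 21 (Li trans to the CH2OPMB group) | [Li]/C(CO[Si](C)(C)C(C)(C)C)=C/COCc1ccc(OC)cc1 | intermediate (not isolated)
23 | (3E)-3-{[(tert-butyldimethylsilyl)oxy]methyl}-5-[(4-methoxybenzyl)oxy]-1-[(4R)-4-[(tert-butyldimethylsilyl)oxy]-2,6,6-trimethylcyclohex-1-en-1-yl]pent-3-en-2-one | COc1ccc(COC/C=C(\CO[Si](C)(C)C(C)(C)C)C(=O)CC2=C(C)C[C@@H](O[Si](C)(C)C(C)(C)C)CC2(C)C)cc1 | intermediate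
24 | (3E)-3-{[(tert-butyldimethylsilyl)oxy]methyl}-5-hydroxy-1-[(4R)-4-[(tert-butyldimethylsilyl)oxy]-2,6,6-trimethylcyclohex-1-en-1-yl]pent-3-en-2-one | OC/C=C(\CO[Si](C)(C)C(C)(C)C)C(=O)CC1=C(C)C[C@@H](O[Si](C)(C)C(C)(C)C)CC1(C)C | intermediate
25 | (3E)-5-bromo-3-{[(tert-butyldimethylsilyl)oxy]methyl}-1-[(4R)-4-[(tert-butyldimethylsilyl)oxy]-2,6,6-trimethylcyclohex-1-en-1-yl]pent-3-en-2-one | BrC/C=C(\CO[Si](C)(C)C(C)(C)C)C(=O)CC1=C(C)C[C@@H](O[Si](C)(C)C(C)(C)C)CC1(C)C | intermediate (not isolated)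
26 | [(2E)-3-{[(tert-butyldimethylsilyl)oxy]methyl}-4-oxo-5-[(4R)-4-[(tert-butyldimethylsilyl)oxy]-2,6,6-trimethylcyclohex-1-en-1-yl]pent-2-en-1-yl]triphenylphosphonium bromide | [Br-].O=C(CC1=C(C)C[C@@H](O[Si](C)(C)C(C)(C)C)CC1(C)C)/C(CO[Si](C)(C)C(C)(C)C)=C/C[P+](c1ccccc1)(c1ccccc1)c1ccccc1 | intermediate
27 | [(2E)-3-(hydroxymethyl)-5-[(4R)-4-hydroxy-2,6,6-trimethylcyclohex-1-en-1-yl]-4-oxopent-2-en-1-yl]triphenylphosphonium bromide | [Br-].O=C(CC1=C(C)C[C@@H](O)CC1(C)C)/C(CO)=C/C[P+](c1ccccc1)(c1ccccc1)c1ccccc1 | intermediate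
28 | (R)-α-ionone, (3E)-4-[(1R)-2,6,6-trimethylcyclohex-2-en-1-yl]but-3-en-2-one | CC(=O)/C=C/[C@H]1C(C)=CCCC1(C)C | starting material
29 | (1E)-3-methyl-1-[(1R)-2,6,6-trimethylcyclohex-2-en-1-yl]penta-1,4-dien-3-ol (3RS) | C=CC(C)(O)/C=C/[C@H]1C(C)=CCCC1(C)C | intermediate
30 | (4R)-4-[(1E)-3-hydroxy-3-methylpenta-1,4-dien-1-yl]-3,5,5-trimethylcyclohex-2-en-1-one | C=CC(C)(O)/C=C/[C@H]1C(C)=CC(=O)CC1(C)C | intermediate
31 | (1R,4R)-4-[(1E)-3-hydroxy-3-methylpenta-1,4-dien-1-yl]-3,5,5-trimethylcyclohex-2-en-1-ol | C=CC(C)(O)/C=C/[C@H]1C(C)=C[C@H](O)CC1(C)C | intermediate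
32 | [(2E,4E)-5-[(1R,4R)-4-hydroxy-2,6,6-trimethylcyclohex-2-en-1-yl]-3-methylpenta-2,4-dien-1-yl]triphenylphosphonium bromide | [Br-].C(/C=C(C)/C=C/[C@H]1C(C)=C[C@H](O)CC1(C)C)[P+](c1ccccc1)(c1ccccc1)c1ccccc1 | intermediate
33 | (2E,4E,6E)-2,7-dimethylocta-2,4,6-trienedial | O=C/C(C)=C/C=C/C=C(C)/C=O | starting material
34 | ylide of 32 | C(/C=C(C)/C=C/[C@H]1C(C)=C[C@H](O)CC1(C)C)=P(c1ccccc1)(c1ccccc1)c1ccccc1 | intermediate (not isolated)
35 | (2E,4E,6E,8E,10E,12E)-13-[(1R,4R)-4-hydroxy-2,6,6-trimethylcyclohex-2-en-1-yl]-2,7,11-trimethyltrideca-2,4,6,8,10,12-hexaenal | O=C/C(C)=C/C=C/C=C(C)/C=C/C=C(C)/C=C/[C@H]1C(C)=C[C@H](O)CC1(C)C | intermediate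
36 | ylide of 27 | O=C(CC1=C(C)C[C@@H](O)CC1(C)C)/C(CO)=C/C=P(c1ccccc1)(c1ccccc1)c1ccccc1 | intermediate (not isolated)
37 | (3R,3′R,6′R)-3,3′,19-trihydroxy-7,8-dihydro-β,ε-caroten-8-one | OC\C(=C/C=C/C(C)=C/C=C/C=C(C)/C=C/C=C(C)/C=C/[C@H]1C(C)=C[C@H](O)CC1(C)C)C(=O)CC1=C(C)C[C@@H](O)CC1(C)C | intermediate
38 | (2E)-dec-2-enoic acid | CCCCCCC/C=C/C(=O)O | starting material
39 | O-[(2E)-dec-2-enoyl]-N,N′-diisopropylisourea | CCCCCCC/C=C/C(=O)OC(=NC(C)C)NC(C)C | intermediate (not isolated)
40 | (3R,3′R,6′R)-3,3′-dihydroxy-8-oxo-7,8-dihydro-β,ε-caroten-19-yl (2E)-dec-2-enoate | CCCCCCC/C=C/C(=O)OC\C(=C/C=C/C(C)=C/C=C/C=C(C)/C=C/C=C(C)/C=C/[C@H]1C(C)=C[C@H](O)CC1(C)C)C(=O)CC1=C(C)C[C@@H](O)CC1(C)C | target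

**Step count**

Total: 20 steps. Longest linear sequence: 11 steps (1–5, 10–13, 19, 20).

**Three steps most likely to fail**

1. Step 4 (key step, proposed new method). What may go wrong: hydrogen-atom transfer to the allenoate instead of the isopropenyl group, conjugate addition of ethanol to the allenoate, reduction of the tertiary radical before it cyclises, or γ-protonation that moves the double bond out of the ring. Fallback (known chemistry, two-electron palladium closure of the same C1–C6 bond): setting out from allenoate 13, hydroiodination (NaI, AcOH, rt; iodide adds to the central allene carbon) would give ethyl (3Z,6S)-6-[(tert-butyldimethylsilyl)oxy]-3-iodo-4,8-dimethylnona-3,8-dienoate F1, the 3E isomer being separated. An intramolecular reductive Heck reaction (Pd(OAc)2, PPh3, HCO2Na, Et4NCl, DMF, 80 °C) would then return to ring ester 14: 6-exo-trig carbopalladation of the isopropenyl group gives a neopentyl-type alkylpalladium without β-hydrogen, which formate reduces to the second methyl group.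

2. Step 19. What may go wrong: slow olefination because a vinylogous keto-stabilised ylide meets a deactivated polyenal, loss of the C9=C10 geometry by rotation in the delocalised ylide, and base-induced decomposition of the enone. Fallback (reversed polarity of the union): alcohol 24 would be oxidised (MnO2, CH2Cl2) to (2E)-3-{[(tert-butyldimethylsilyl)oxy]methyl}-4-oxo-5-[(4R)-4-[(tert-butyldimethylsilyl)oxy]-2,6,6-trimethylcyclohex-1-en-1-yl]pent-2-enal F2. Aldehyde 35 would be reduced (NaBH4, MeOH, 0 °C) to (2E,4E,6E,8E,10E,12E)-13-[(1R,4R)-4-hydroxy-2,6,6-trimethylcyclohex-2-en-1-yl]-2,7,11-trimethyltrideca-2,4,6,8,10,12-hexaen-1-ol F3 and converted (PPh3·HBr, CH2Cl2, 0 °C) into the corresponding C25 triphenylphosphonium bromide F4. NaOMe would give the C25 ylide F5, whose Wittig reaction with F2 at −20 °C would give (3R,3′R,6′R)-3,19-bis[(tert-butyldimethylsilyl)oxy]-3′-hydroxy-7,8-dihydro-β,ε-caroten-8-one F6. Buffered HF·pyridine in THF would return to triol 37.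

3. Step 15. What may go wrong: peroxy-radical attack at the doubly allylic C6–H or at the dienyl carbinol side chain, and over-oxidation. Fallback (C3 is oxidised before the vinyl carbinol is made): setting out from ketone 28, ketalisation (ethylene glycol, HC(OMe)3, PPTS) would give 2-methyl-2-{(E)-2-[(1R)-2,6,6-trimethylcyclohex-2-en-1-yl]ethenyl}-1,3-dioxolane F7. The same allylic oxidation would give (4R)-3,5,5-trimethyl-4-[(E)-2-(2-methyl-1,3-dioxolan-2-yl)ethenyl]cyclohex-2-en-1-one F8, and L-Selectride would give (1R,4R)-3,5,5-trimethyl-4-[(E)-2-(2-methyl-1,3-dioxolan-2-yl)ethenyl]cyclohex-2-en-1-ol F9. Mild hydrolysis (PPTS, acetone/H2O) would give (3E)-4-[(1R,4R)-4-hydroxy-2,6,6-trimethylcyclohex-2-en-1-yl]but-3-en-2-one F10, and vinylmagnesium bromide (3 equiv, THF) would return to diol 31.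

Further compounds
F1 | step 4 | ethyl (3Z,6S)-6-[(tert-butyldimethylsilyl)oxy]-3-iodo-4,8-dimethylnona-3,8-dienoate | CCOC(=O)C/C(I)=C(C)/C[C@@H](O[Si](C)(C)C(C)(C)C)CC(C)=C
F2 | step 19 | (2E)-3-{[(tert-butyldimethylsilyl)oxy]methyl}-4-oxo-5-[(4R)-4-[(tert-butyldimethylsilyl)oxy]-2,6,6-trimethylcyclohex-1-en-1-yl]pent-2-enal | O=C/C=C(\CO[Si](C)(C)C(C)(C)C)C(=O)CC1=C(C)C[C@@H](O[Si](C)(C)C(C)(C)C)CC1(C)C
F3 | step 19 | (2E,4E,6E,8E,10E,12E)-13-[(1R,4R)-4-hydroxy-2,6,6-trimethylcyclohex-2-en-1-yl]-2,7,11-trimethyltrideca-2,4,6,8,10,12-hexaen-1-ol | OC/C(C)=C/C=C/C=C(C)/C=C/C=C(C)/C=C/[C@H]1C(C)=C[C@H](O)CC1(C)C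
F4 | step 19 | [(2E,4E,6E,8E,10E,12E)-13-[(1R,4R)-4-hydroxy-2,6,6-trimethylcyclohex-2-en-1-yl]-2,7,11-trimethyltrideca-2,4,6,8,10,12-hexaen-1-yl]triphenylphosphonium bromide | [Br-].C(/C(C)=C/C=C/C=C(C)/C=C/C=C(C)/C=C/[C@H]1C(C)=C[C@H](O)CC1(C)C)[P+](c1ccccc1)(c1ccccc1)c1ccccc1
F5 | step 19 | ylide of F4 | C(/C(C)=C/C=C/C=C(C)/C=C/C=C(C)/C=C/[C@H]1C(C)=C[C@H](O)CC1(C)C)=P(c1ccccc1)(c1ccccc1)c1ccccc1
F6 | step 19 | (3R,3′R,6′R)-3,19-bis[(tert-butyldimethylsilyl)oxy]-3′-hydroxy-7,8-dihydro-β,ε-caroten-8-one | CC(C)(C)[Si](C)(C)OC\C(=C/C=C/C(C)=C/C=C/C=C(C)/C=C/C=C(C)/C=C/[C@H]1C(C)=C[C@H](O)CC1(C)C)C(=O)CC1=C(C)C[C@@H](O[Si](C)(C)C(C)(C)C)CC1(C)C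
F7 | step 15 | 2-methyl-2-{(E)-2-[(1R)-2,6,6-trimethylcyclohex-2-en-1-yl]ethenyl}-1,3-dioxolane | CC2(OCCO2)/C=C/[C@H]1C(C)=CCCC1(C)C
F8 | step 15 | (4R)-3,5,5-trimethyl-4-[(E)-2-(2-methyl-1,3-dioxolan-2-yl)ethenyl]cyclohex-2-en-1-one | CC2(OCCO2)/C=C/[C@H]1C(C)=CC(=O)CC1(C)C
F9 | step 15 | (1R,4R)-3,5,5-trimethyl-4-[(E)-2-(2-methyl-1,3-dioxolan-2-yl)ethenyl]cyclohex-2-en-1-ol | CC2(OCCO2)/C=C/[C@H]1C(C)=C[C@H](O)CC1(C)C
F10 | step 15 | (3E)-4-[(1R,4R)-4-hydroxy-2,6,6-trimethylcyclohex-2-en-1-yl]but-3-en-2-one | CC(=O)/C=C/[C@H]1C(C)=C[C@H](O)CC1(C)C
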